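**Plan**

1. Cuts: the O5–benzyl bond (last step), then C4–C4a and O1–C2 together (the whole δ-lactone ring, key step), then the O4'–benzyl bond and the aryl–C(=O) bond back to phloroglucinol.
2. Enabling feature: C4a lies between the oxygen-bearing ring carbons C5 and C8a of a phloroglucinol ring (the enol of a cyclohexanetrione), so it is a carbon nucleophile. O1–C2(=O)–C3–C4(Ph) is a cinnamoyl unit at the acid oxidation level, so the benzyl-protected target is the exact 1:1 adduct of ketone 5 and phenylpropynal 6.
3. Regiochemistry comes from symmetry: with O4' capped, the two ring CH and the two free OH of 5 are pairwise equivalent and each CH has only one free neighbouring oxygen. Only the 8-acyl lactone can form; the 6-acyl isomer cannot.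
4. Forward order: Hoesch C-acylation of phloroglucinol, 4'-O-benzylation, carbene-catalysed redox-neutral [3+3] annulation (the only ring closure), hydrogenolysis.
5. Stereochemistry: C4 is the only stereocentre. It is set by the chiral triazolylidene in the C4–C4a bond formation and is not touched by the neutral last step.

Key step: step 3

Assumption: the catalyst antipode that delivers (4S) in step 3 is fixed in a first run and the route is written for it; both antipodes are commercial.

**Route**

Step 1
Reactants: 1 phloroglucinol; 2 3-phenylpropanenitrile
Product: 4 3-phenyl-1-(2,4,6-trihydroxyphenyl)propan-1-one, via ketiminium chloride 3 (not isolated)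
Conditions: HCl (g), ZnCl2 (0.2 equiv), Et2O, 0 °C; then H2O, reflux
Reagents that add atoms: water (O)
Why: Hoesch acylation, in which the protonated nitrile attacks the C3-symmetric ring once, the aryl ketiminium salt 3 is too electron-poor for a second acylation, and hot water hydrolyses it to the ketone; no stereocentre is formed.

Step 2
Reactants: 4 3-phenyl-1-(2,4,6-trihydroxyphenyl)propan-1-one
Product: 5 1-[4-(benzyloxy)-2,6-dihydroxyphenyl]-3-phenylpropan-1-one
Conditions: BnBr (1.0 equiv), KHCO3 (1.1 equiv), DMF, 40 °C
Reagents that add atoms: benzyl bromide (BrCc1ccccc1)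
Why: Williamson ether synthesis under bicarbonate control, in which only the para hydroxyl (a vinylogous carboxylic acid not tied to the ketone by a hydrogen bond) is ionised by the weak base, so O4' should be benzylated and the two ortho hydroxyls left free.

Step 3
Reactants: 5 1-[4-(benzyloxy)-2,6-dihydroxyphenyl]-3-phenylpropan-1-one; 6 3-phenylprop-2-ynal
Product: 8 (4S)-5-(benzyloxy)-7-hydroxy-4-phenyl-8-(3-phenylpropanoyl)-3,4-dihydro-2H-chromen-2-one, via cinnamoyl azolium chloride 7 (not isolated)
Conditions: 6 (1.1 equiv, slow addition), cis-2-mesityl-5a,10b-dihydro-4H,6H-indeno[2,1-b][1,2,4]triazolo[4,3-d][1,4]oxazin-2-ium chloride (10 mol%, the one antipode that gives (4S)-8), iPr2NEt (10 mol%), toluene, 40 °C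
Reagents that add atoms: none
Why: The carbene adds to the aldehyde of 6 and proton transfer through the allenol gives the (E)-cinnamoyl azolium 7 without any oxidant, which spares the oxidation-prone phenol; the closest known reaction type is the carbene-catalysed annulation of ynals or enals with naphthols and other stable enols to 4-substituted 3,4-dihydropyran-2-ones. A free ortho hydroxyl of 5 adds to the acyl carbon and C3' then bonds to the β-carbon in a Coates–Claisen-type [3,3] shift (formally a conjugate addition of the arene), after which rearomatisation and tautomerisation leave a β-aryl acyl azolium. The lactone ring closes by 6-exo-trig attack of O2' on this acyl azolium (addition–elimination), which forms O1–C2 and releases the carbene. C4 is created in the C–C bond-forming event and its configuration is controlled by the cis-fused indane of the catalyst, which covers one face of the s-cis enoyl azolium so that the arene adds to the other. The step needs site selectivity over two ring CH and three oxygens, and the substrate secures it by symmetry: O4' is benzylated, C3'/C5' and O2'/O6' are equivalent, and the only free oxygen next to the new bond is the one that must become O1. A second annulation at C6 should be slow because the last hydroxyl is tied to the C8 ketone by a hydrogen bond and the ring has lost a phenolic donor, while a 2'-O-cinnamate from direct O-acylation or a reopened lactone is an activated aryl ester that the carbene returns to the same acyl azolium, which can close on O2' only.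

Step 4
Reactants: 8 (4S)-5-(benzyloxy)-7-hydroxy-4-phenyl-8-(3-phenylpropanoyl)-3,4-dihydro-2H-chromen-2-one
Product: 9 (4S)-5,7-dihydroxy-4-phenyl-8-(3-phenylpropanoyl)-3,4-dihydro-2H-chromen-2-one
Conditions: H2 (1 atm), 10% Pd/C, EtOAc, 23 °C
Reagents that add atoms: none
Why: Hydrogenolysis of the aryl benzyl ether over Pd/C in a neutral, aprotic medium, in which the chelated 2-hydroxyaryl ketone (a vinylogous ester) and the lactone should not be reduced, C4 carries no C–O bond that could be cleaved, and nothing in the medium can epimerise it, so the (4S) configuration is kept.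

**Compound list**

1 | phloroglucinol (benzene-1,3,5-triol) | Oc1cc(O)cc(O)c1 | starting material
2 | 3-phenylpropanenitrile | N#CCCc1ccccc1 | starting material
3 | 3-phenyl-1-(2,4,6-trihydroxyphenyl)propan-1-iminium chloride (ketiminium chloride) | [NH2+]=C(CCc1ccccc1)c1c(O)cc(O)cc1O.[Cl-] | intermediate
4 | 3-phenyl-1-(2,4,6-trihydroxyphenyl)propan-1-one (2',4',6'-trihydroxydihydrochalcone) | O=C(CCc1ccccc1)c1c(O)cc(O)cc1O | intermediate
5 | 1-[4-(benzyloxy)-2,6-dihydroxyphenyl]-3-phenylpropan-1-one | O=C(CCc1ccccc1)c1c(O)cc(OCc2ccccc2)cc1O | intermediate
6 | 3-phenylprop-2-ynal | O=CC#Cc1ccccc1 | starting material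
7 | cis-2-mesityl-1-[(E)-3-phenylprop-2-enoyl]-5a,10b-dihydro-4H,6H-indeno[2,1-b][1,2,4]triazolo[4,3-d][1,4]oxazin-2-ium chloride (cinnamoyl group on the carbene carbon, between the N-mesityl and the ring-fusion nitrogen; hand of the catalyst not drawn) | Cc1cc(C)c(c(C)c1)[n+]1c(C(=O)/C=C/c5ccccc5)n2C3c4ccccc4CC3OCc2n1.[Cl-] | intermediate
8 | (4S)-5-(benzyloxy)-7-hydroxy-4-phenyl-8-(3-phenylpropanoyl)-3,4-dihydro-2H-chromen-2-one | O=C1C[C@@H](c2ccccc2)c2c(OCc3ccccc3)cc(O)c(C(=O)CCc3ccccc3)c2O1 | intermediate
9 | (4S)-5,7-dihydroxy-4-phenyl-8-(3-phenylpropanoyl)-3,4-dihydro-2H-chromen-2-one | O=C1C[C@@H](c2ccccc2)c2c(O)cc(O)c(C(=O)CCc3ccccc3)c2O1 | target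

**Step count and risks**

Total step count: 4. Longest linear sequence: 4.

Steps most likely to fail:

Step 3. The carbene cycle may be outrun by oxa-Michael addition of the phenoxide to the ynal, the facial selectivity may be insufficient on this hindered, ketone-bearing phenol, or a second annulation may set in at C6. The fallback forms the C4–Ph bond instead of C4–C4a. From 5, Pd-catalysed hydroarylation–lactonisation with ethyl propiolate (Pd2(dba)3 cat., NaOAc, HCO2H, 25 °C) should give 5-(benzyloxy)-7-hydroxy-8-(3-phenylpropanoyl)-2H-chromen-2-one F1, again a single regioisomer by the symmetry of 5. Rh(I)/(S)-SEGPHOS-catalysed 1,4-addition of phenylboronic acid (dioxane/H2O, 60 °C; ligand antipode chosen for (4S)) then returns to the route at 8.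

Step 2. Site selectivity may be poor: benzylation of an ortho hydroxyl, double benzylation, or some C-benzylation. The fallback protects all three hydroxyls and then deprotects selectively. From 4, exhaustive benzylation (BnBr excess, K2CO3, DMF, 70 °C) should give 3-phenyl-1-[2,4,6-tris(benzyloxy)phenyl]propan-1-one F2. Chelation-controlled cleavage of the two benzyl ethers ortho to the carbonyl with MgBr2·OEt2 (toluene/Et2O, 80 °C), which the para ether cannot undergo for lack of a neighbouring carbonyl, then returns to the route at 5.

Step 4. Hydrogen may also be taken up by the aryl ketone (reduction to the benzylic alcohol and on to the methylene compound) before the ether is gone. The fallback is a heterolytic instead of a reductive cleavage. From 8, BCl3 with pentamethylbenzene as benzyl-cation trap (CH2Cl2, −78 °C) should give 9 directly. The scavenger keeps the benzyl cation away from the free C6 position, the low temperature protects C4, and no new compound is made (F0).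

Further compounds
F1 | step 3 | 5-(benzyloxy)-7-hydroxy-8-(3-phenylpropanoyl)-2H-chromen-2-one | O=C1C=Cc2c(OCc3ccccc3)cc(O)c(C(=O)CCc3ccccc3)c2O1
F2 | step 2 | 3-phenyl-1-[2,4,6-tris(benzyloxy)phenyl]propan-1-one | O=C(CCc1ccccc1)c1c(OCc2ccccc2)cc(OCc2ccccc2)cc1OCc1ccccc1
F0 | step 4 | none | none
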